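The route rests on forming the ring-fusion bond C3a–C7a by a pinacol-terminated Prins cyclization. Condensation of 3,4,5-trimethoxybenzaldehyde with an (R)-malic-acid-derived (Z)-allylic diol gives a dioxolane; its oxocarbenium ion closes onto the alkene to a six-membered oxane cation, which contracts to the oxolane ring when C7a shifts from C4 to C3a. One operation forms C2–C3 and C3a–C7a and sets C2, C3 and the quaternary C3a. The step exploits the O1–C7a–C3a–C4 array: C4, later the vinylic CH of the cyclohexadienone ring, appears as a formyl group. Aldol condensation then closes the carbocycle and a Saegusa–Ito oxidation installs C7=C7a.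

Key step: step 6

Remark on the chemistry: atom labels (O1, C2, C3, C3a, C4–C7, C7a) follow the benzofuranone numbering of the target in all intermediates; 12 is drawn as the open hydroxy ketone although it should rest mainly as its five-membered lactol, and the carbinol centre made in step 4 is lost in step 6, so either epimer serves.

Step 1
Reactants: 1 acetaldehyde
Product: 2 1,1-dibromoprop-1-ene
Conditions: CBr4, PPh3, CH2Cl2, 0 °C
Reagents that add atoms: carbon tetrabromide, BrC(Br)(Br)Br
Why: Ramirez gem-dibromoolefination (first stage of the Corey–Fuchs sequence) should turn the aldehyde into the 1,1-dibromoalkene, the carbon from CBr4 being the future quaternary C3a.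

Step 2
Reactants: 2 1,1-dibromoprop-1-ene; 3 allyltributylstannane
Product: 4 (4Z)-4-bromohexa-1,4-diene
Conditions: Pd2(dba)3 (tris(dibenzylideneacetone)dipalladium, cat.), tri(2-furyl)phosphine, THF, 60 °C
Reagents that add atoms: none
Why: Stille coupling of a 1,1-dibromoalkene should occur once, at the less hindered C–Br bond trans to the methyl group, so that the remaining bromine is cis to methyl.

Step 3
Reactants: 4 (4Z)-4-bromohexa-1,4-diene; 5 [(4R)-2,2-dimethyl-5-oxo-1,3-dioxolan-4-yl]acetic acid
Product: 9 (3R,5Z)-3-hydroxy-4-oxo-5-(prop-2-en-1-yl)hept-5-enoic acid, via lithium carboxylate 6 (not isolated), via vinyllithium 7 (not isolated), via tetrahedral adduct 8 (not isolated)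
Conditions: 4, t-BuLi (2 equiv), Et2O, −78 °C; 5, LiN(SiMe3)2 (1 equiv), THF, −78 °C; combine at −78 °C; then 1 M HCl
Reagents that add atoms: none
Why: Bromine–lithium exchange (retention of alkene geometry) followed by nucleophilic acyl substitution at the activated dioxolanone carbonyl should stop at the ketone stage because adduct 8 persists until acidic work-up, which also releases acetone; the acid is shielded as its lithium salt and the malic-acid stereocentre is not touched.

Step 4
Reactants: 9 (3R,5Z)-3-hydroxy-4-oxo-5-(prop-2-en-1-yl)hept-5-enoic acid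
Product: 11 (4R,5S)-5-[(2Z)-hexa-2,5-dien-3-yl]-4-hydroxyoxolan-2-one, via dihydroxy acid 10 (not isolated)
Conditions: NaBH4, CeCl3·7H2O, MeOH, −78 °C; then TsOH·H2O (cat.), CH2Cl2, rt
Reagents that add atoms: none
Why: Luche reduction should reduce the enone carbonyl 1,2 and, through chelation of the α-hydroxy ketone, mainly to the anti diol, whose γ-hydroxy acid lactonizes under acid; the new carbinol carbon becomes the formyl carbon in step 6, so its configuration does not reach the target.

Step 5
Reactants: 11 (4R,5S)-5-[(2Z)-hexa-2,5-dien-3-yl]-4-hydroxyoxolan-2-one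
Product: 12 (4R,5S,6Z)-4,5-dihydroxy-1-methoxy-6-(prop-2-en-1-yl)oct-6-en-2-one
Conditions: Bu3SnCH2OMe, n-BuLi, THF, −78 °C (2.5 equiv MeOCH2Li); then 11, −78 °C; AcOH
Reagents that add atoms: tributyl(methoxymethyl)stannane, CCCC[Sn](CCCC)(CCCC)COC (delivered as methoxymethyllithium, [Li]COC)
Why: Tin–lithium exchange gives methoxymethyllithium, whose addition to the lactone carbonyl (after deprotonation of the free hydroxyl) should stop at the lactol stage because the lithium hemiketalate does not collapse at −78 °C; this installs C5 with its methoxy group and C6 as the ketone.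

Step 6
Reactants: 12 (4R,5S,6Z)-4,5-dihydroxy-1-methoxy-6-(prop-2-en-1-yl)oct-6-en-2-one; 13 3,4,5-trimethoxybenzaldehyde
Product: 15 (2R,3R,4S,5R)-2-(3-methoxy-2-oxopropyl)-4-methyl-3-(prop-2-en-1-yl)-5-(3,4,5-trimethoxyphenyl)oxolane-3-carbaldehyde, via benzylidene acetal 14 (not isolated)
Conditions: 13, PPTS (cat.), MgSO4, CH2Cl2, rt; then SnCl4 (2.5 equiv), −78 → −20 °C
Reagents that add atoms: none
Why: Pinacol-terminated Prins cyclization (Prins–pinacol): SnCl4 opens the dioxolane of 14 to the (E)-oxocarbenium ion on the oxygen of the future C7a, the methyl-bearing alkene carbon (future C3) attacks its carbon (future C2) through a chair, and in the resulting tertiary oxan-4-yl cation the ring bond C7a–C4 migrates to the cationic C3a, which forms C3a–C7a and turns the carbinol carbon into the formyl group. The closest known reaction type is the Lewis-acid rearrangement of allylic diol acetals to 3-acyl- and 3-formyltetrahydrofurans; a 2-oxonia-Cope shift followed by 5-(enolexo)-endo-trig aldol closure would give the same product. The transient oxane ring closes 6-endo-trig and the oxolane ring arises from it by 1,2-shift (ring contraction). C2 and C3 are set by the chair, in which the aryl group and the ketone side chain are equatorial and the methyl of the Z-alkene is axial (aryl cis to methyl); C3a is set by suprafacial migration of C7a onto the face syn to C2, leaving formyl cis and allyl trans to the methyl; the absolute sense derives from the malic-acid carbon C7a, which migrates with retention and is cleared in step 8. The step needs Markovnikov attack by the trisubstituted alkene (tertiary cation; the terminal allyl alkene cannot reach the oxocarbenium carbon in a small ring) and ring-bond migration in preference to a 1,2-hydride shift from the carbinol carbon; the latter is expected from the behaviour of secondary allylic carbinols in this reaction but is not secured by the substrate.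

Step 7
Reactants: 15 (2R,3R,4S,5R)-2-(3-methoxy-2-oxopropyl)-4-methyl-3-(prop-2-en-1-yl)-5-(3,4,5-trimethoxyphenyl)oxolane-3-carbaldehyde
Product: 17 (2R,3S,3aS,7aR)-5-methoxy-3-methyl-3a-(prop-2-en-1-yl)-2-(3,4,5-trimethoxyphenyl)-3,3a,7,7a-tetrahydro-1-benzofuran-6(2H)-one, via aldol adduct 16 (not isolated)
Conditions: K2CO3, MeOH, rt → 50 °C
Reagents that add atoms: none
Why: Intramolecular aldol condensation: the enolate on the methoxy-bearing carbon (C5) adds to the non-enolizable neopentyl aldehyde (C4) in a 6-(enolexo)-exo-trig closure and E1cB loss of water gives the 2-methoxy enone; the cis disposition of formyl and side chain on the oxolane secures the cis ring fusion, and no stereocentre of the target is enolizable.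

Step 8
Reactants: 17 (2R,3S,3aS,7aR)-5-methoxy-3-methyl-3a-(prop-2-en-1-yl)-2-(3,4,5-trimethoxyphenyl)-3,3a,7,7a-tetrahydro-1-benzofuran-6(2H)-one
Product: 19 (2R,3S,3aS)-5-methoxy-3-methyl-3a-(prop-2-en-1-yl)-2-(3,4,5-trimethoxyphenyl)-3,3a-dihydro-1-benzofuran-6(2H)-one, via silyl dienol ether 18 (not isolated)
Conditions: TMSOTf, Et3N, CH2Cl2, 0 °C; then Pd(OAc)2 (1.1 equiv), MeCN, rt
Reagents that add atoms: none
Why: Saegusa–Ito oxidation: the ketone can enolize only toward C7, and the palladium enolate formed from 18 and Pd(OAc)2 can lose only the C7a hydrogen by β-hydride elimination, which installs the C7=C7a enol ether double bond, removes the auxiliary stereocentre at C7a and leaves C2, C3 and C3a untouched.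

Compound list
1 | acetaldehyde | CC=O | starting material
2 | 1,1-dibromoprop-1-ene | CC=C(Br)Br | intermediate
3 | allyltributylstannane (tributyl(prop-2-en-1-yl)stannane) | C=CC[Sn](CCCC)(CCCC)CCCC | starting material
4 | (4Z)-4-bromohexa-1,4-diene (bromine cis to methyl) | C/C=C(Br)/CC=C | intermediate
5 | [(4R)-2,2-dimethyl-5-oxo-1,3-dioxolan-4-yl]acetic acid (acetonide of (R)-malic acid) | OC(=O)C[C@H]1OC(C)(C)OC1=O | starting material
6 | lithium [(4R)-2,2-dimethyl-5-oxo-1,3-dioxolan-4-yl]acetate | [Li+].[O-]C(=O)C[C@H]1OC(C)(C)OC1=O | intermediate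
7 | [(2E)-hexa-2,5-dien-3-yl]lithium (lithium cis to methyl) | C/C=C([Li])/CC=C | intermediate
8 | dilithium {(4R)-5-[(2Z)-hexa-2,5-dien-3-yl]-2,2-dimethyl-5-oxido-1,3-dioxolan-4-yl}acetate (tetrahedral adduct, new ketal centre unassigned) | [Li+].[Li+].[O-]C(=O)C[C@H]1OC(C)(C)OC1([O-])/C(CC=C)=C\C | intermediate
9 | (3R,5Z)-3-hydroxy-4-oxo-5-(prop-2-en-1-yl)hept-5-enoic acid | OC(=O)C[C@@H](O)C(=O)/C(CC=C)=C\C | intermediate
10 | (3R,4S,5Z)-3,4-dihydroxy-5-(prop-2-en-1-yl)hept-5-enoic acid | OC(=O)C[C@@H](O)[C@@H](O)/C(CC=C)=C\C | intermediate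
11 | (4R,5S)-5-[(2Z)-hexa-2,5-dien-3-yl]-4-hydroxyoxolan-2-one | O=C1C[C@@H](O)[C@H](/C(CC=C)=C\C)O1 | intermediate
12 | (4R,5S,6Z)-4,5-dihydroxy-1-methoxy-6-(prop-2-en-1-yl)oct-6-en-2-one (open form of the lactol) | COCC(=O)C[C@@H](O)[C@@H](O)/C(CC=C)=C\C | intermediate
13 | 3,4,5-trimethoxybenzaldehyde | COc1cc(C=O)cc(OC)c1OC | starting material
14 | 1-{(4R,5S)-5-[(2Z)-hexa-2,5-dien-3-yl]-2-(3,4,5-trimethoxyphenyl)-1,3-dioxolan-4-yl}-3-methoxypropan-2-one (both acetal epimers) | COCC(=O)C[C@H]1OC(c2cc(OC)c(OC)c(OC)c2)O[C@H]1/C(CC=C)=C\C | intermediate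
15 | (2R,3R,4S,5R)-2-(3-methoxy-2-oxopropyl)-4-methyl-3-(prop-2-en-1-yl)-5-(3,4,5-trimethoxyphenyl)oxolane-3-carbaldehyde (aryl, methyl, formyl and side chain on one face, allyl on the other) | C=CC[C@@]1(C=O)[C@H](C)[C@H](c2cc(OC)c(OC)c(OC)c2)O[C@@H]1CC(=O)COC | intermediate
16 | 4-hydroxy-5-methoxy-3-methyl-3a-(prop-2-en-1-yl)-2-(3,4,5-trimethoxyphenyl)hexahydro-1-benzofuran-6(2H)-one (C2, C3, C3a, C7a as in 17; C4 and C5 epimers) | C=CC[C@]12C(O)C(OC)C(=O)C[C@H]1O[C@@H](c1cc(OC)c(OC)c(OC)c1)[C@H]2C | intermediate
17 | (2R,3S,3aS,7aR)-5-methoxy-3-methyl-3a-(prop-2-en-1-yl)-2-(3,4,5-trimethoxyphenyl)-3,3a,7,7a-tetrahydro-1-benzofuran-6(2H)-one | C=CC[C@]12C=C(OC)C(=O)C[C@H]1O[C@@H](c1cc(OC)c(OC)c(OC)c1)[C@H]2C | intermediate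
18 | (2R,3S,3aS,7aR)-5-methoxy-3-methyl-3a-(prop-2-en-1-yl)-2-(3,4,5-trimethoxyphenyl)-6-[(trimethylsilyl)oxy]-2,3,3a,7a-tetrahydro-1-benzofuran | C=CC[C@]12C=C(OC)C(O[Si](C)(C)C)=C[C@H]1O[C@@H](c1cc(OC)c(OC)c(OC)c1)[C@H]2C | intermediate
19 | (2R,3S,3aS)-5-methoxy-3-methyl-3a-(prop-2-en-1-yl)-2-(3,4,5-trimethoxyphenyl)-3,3a-dihydro-1-benzofuran-6(2H)-one | C=CC[C@]12C=C(OC)C(=O)C=C1O[C@@H](c1cc(OC)c(OC)c(OC)c1)[C@H]2C | target

Total step count: 8. Longest linear sequence: 8 steps (acetaldehyde 1 to target 19 through steps 1–8); building blocks 5 and 13 enter at steps 3 and 6.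

Steps most likely to fail

Step 6. The substrate may be diverted before the oxocarbenium ion meets the alkene: the lactol form of 12 can dehydrate toward a furan under acid, and acetal formation may stay incomplete, so that SnCl4 meets free hydroxy ketone. The fallback installs the acetal before the ketone exists. It sets out from 11: ring opening with Me(MeO)NH·HCl and Me3Al should give (3R,4S,5Z)-3,4-dihydroxy-N-methoxy-N-methyl-5-(prop-2-en-1-yl)hept-5-enamide F1. Acetalization of F1 with 13 (HC(OMe)3, PPTS) should give 2-{(4R,5S)-5-[(2Z)-hexa-2,5-dien-3-yl]-2-(3,4,5-trimethoxyphenyl)-1,3-dioxolan-4-yl}-N-methoxy-N-methylacetamide F2. Methoxymethyllithium then converts the Weinreb amide into the ketone, which is 14, now isolated and free of any hydroxy ketone. The route is rejoined at 14, which is treated with SnCl4 at −78 °C as in step 6 to give 15.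

Step 3. The tetrahedral adduct may collapse before work-up (second addition of 7), or the basic vinyllithium may deprotonate the dioxolanone α-carbon, with loss of material and of configuration at the malic-acid centre. The fallback replaces the dioxolanone by an aldehyde and sets out from 4 (as 7) and commercial dimethyl (R)-malate. Silylation (TBSCl, imidazole) should give dimethyl (2R)-2-[(tert-butyldimethylsilyl)oxy]butanedioate F3. Reduction of the ester next to the silyloxy group (i-Bu2AlH, 1 equiv, toluene, −78 °C) should give methyl (3R)-3-[(tert-butyldimethylsilyl)oxy]-4-oxobutanoate F4. Addition of 7 (transmetalated with CeCl3) under Felkin–Anh control and lactonization on mildly acidic work-up should give (4R,5S)-4-[(tert-butyldimethylsilyl)oxy]-5-[(2Z)-hexa-2,5-dien-3-yl]oxolan-2-one F5. Desilylation (TBAF, AcOH) returns to the route at 11.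

Step 8. Palladium may engage the terminal allyl alkene, or β-hydride elimination from the palladium enolate may stay incomplete, so that the oxidation stalls or gives mixtures. The fallback uses a selenoxide elimination and sets out from 17 through 18: PhSeCl at −78 °C should give 5-methoxy-3-methyl-7-(phenylselanyl)-3a-(prop-2-en-1-yl)-2-(3,4,5-trimethoxyphenyl)-3,3a,7,7a-tetrahydro-1-benzofuran-6(2H)-one F6. Oxidation (H2O2, pyridine, 0 °C) and syn-elimination of the selenoxide toward the C7a hydrogen returns to the route at 19.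

Further compounds
F1 | step 6 | (3R,4S,5Z)-3,4-dihydroxy-N-methoxy-N-methyl-5-(prop-2-en-1-yl)hept-5-enamide | CON(C)C(=O)C[C@@H](O)[C@@H](O)/C(CC=C)=C\C
F2 | step 6 | 2-{(4R,5S)-5-[(2Z)-hexa-2,5-dien-3-yl]-2-(3,4,5-trimethoxyphenyl)-1,3-dioxolan-4-yl}-N-methoxy-N-methylacetamide | CON(C)C(=O)C[C@H]1OC(c2cc(OC)c(OC)c(OC)c2)O[C@H]1/C(CC=C)=C\C
F3 | step 3 | dimethyl (2R)-2-[(tert-butyldimethylsilyl)oxy]butanedioate | COC(=O)C[C@@H](O[Si](C)(C)C(C)(C)C)C(=O)OC
F4 | step 3 | methyl (3R)-3-[(tert-butyldimethylsilyl)oxy]-4-oxobutanoate | COC(=O)C[C@@H](O[Si](C)(C)C(C)(C)C)C=O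
F5 | step 3 | (4R,5S)-4-[(tert-butyldimethylsilyl)oxy]-5-[(2Z)-hexa-2,5-dien-3-yl]oxolan-2-one | O=C1C[C@@H](O[Si](C)(C)C(C)(C)C)[C@H](/C(CC=C)=C\C)O1
F6 | step 8 | 5-methoxy-3-methyl-7-(phenylselanyl)-3a-(prop-2-en-1-yl)-2-(3,4,5-trimethoxyphenyl)-3,3a,7,7a-tetrahydro-1-benzofuran-6(2H)-one (C7 epimers) | C=CC[C@]12C=C(OC)C(=O)C([Se]c3ccccc3)[C@H]1O[C@@H](c1cc(OC)c(OC)c(OC)c1)[C@H]2C
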